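## Structural features

The target is a germacrane-type sesquiterpene lactone: a ten-membered carbocycle (C1–C10) bridged by an oxygen from C3 to C10, which forms a 3(2H)-furanone (O, C10, C1 ketone, C2=C3), and trans-fused at C7–C8 to an α-methylene-γ-butyrolactone (C11, C12, exocyclic C13, lactone oxygen on C8). C3 is linked to C6 through the Z-trisubstituted alkene C4=C5 (methyl C15), so the furanone, this alkene and the C1 ketone form one cross-conjugated dienone; C6 carries a (2S,3R)-2,3-dimethyloxirane-2-carboxylate. C6 (R), C7 (R) and C8 (S) are contiguous; the quaternary C10 (R, methyl C14) is insulated from C8 by the C9 methylene; two further centres sit on the epoxy ester. Fragile groups are the exocyclic methylene lactone (Michael acceptor), the epoxy ester, the allylic C6 ester with possible acyl or lactone migration between O6 and O8, and the vinylogous ester of the furanone. The real difficulty is to close the strained, oxygen-bridged ten-membered ring with a Z alkene while holding the C6–C7–C8 triad in the right relation to remote C10, and to carry the methylene lactone through to the end. The key step uses the fact that C8, C7 and C11 are the γ, β and α carbons of a butenolide: C6 enters at C7 as a nucleophilic formyl equivalent, C13 enters at C11 as an electrophile, and the trans,trans arrangement follows from the single C8 centre.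

## Logic of the disconnections

42 ⇒ 40 (via 41). The C11=C13 alkene is not cut but masked: in 40, C13 carries NMe2 and C11 is sp3. This removes the most fragile group from all earlier steps; the forward step must N-methylate and eliminate without touching the epoxy ester.

40 ⇒ 34 + 38 (via 39). The C6–O acyl bond is cut. This takes two stereocentres and the epoxide out of the main line and makes the route convergent. The forward step must acylate a hindered allylic carbinol; it is done while C13 is still masked so that a free O6 never meets the basic elimination conditions.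

38 ⇒ 37 ⇒ 36 ⇒ 35. The two epoxide C–O bonds come from one reagent-controlled epoxidation of an allylic alcohol, which fixes both centres at once; the oxidation back to the acid must not open the ring.

34 ⇒ 32 (via 33). The C5–C6 bond is cut, opening the ten-membered ring between an sp2 carbon bearing iodide and an aldehyde carbon. All other centres are already present in 32. The forward step needs selective metalation of C5–I, retention of the Z geometry, face selectivity at C6 and high dilution.

32 ⇒ 31 ⇒ 29 (via 30) ⇒ 22 + 28. The C6 aldehyde is a thioacetal in 31. The furanone O–C3 bond is cut because a furanone is an isomer of a γ-hydroxy ynone. The C2–C3 bond is cut as an alkynyl–acyl bond, so 28 delivers C3, C4, C5, C15 and the iodide with fixed geometry. The forward acylation must avoid strong base (acidic C11–H), and the ring closure must spare the β-iodo enone.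

28 ⇒ 27 ⇒ 26 ⇒ 25 ⇒ 23 (via 24). The C4–C15 and C5–I bonds are made anti across an alkyne, which sets the Z geometry in one step.

22 ⇒ 21. Only the two silyl caps differ; no skeletal bond is cut.

21 ⇒ 16 + 17 + 18 (via 19 and 20). The C6–C7 and C11–C13 bonds are cut. A flat butenolide with one stereocentre replaces a trisubstituted lactone; the forward step needs 1,4-regioselectivity and attack anti to the C9 side chain.

16 ⇒ 14 (via 15) ⇒ 13 ⇒ 12 ⇒ 9 + 10 (via 11). The lactone C12–O bond and the cis C7=C11 alkene come from a γ-hydroxy ynoate; the C7–C8 bond is cut to an aldehyde and an acetylide. C8 is set by reagent-controlled ynone reduction, independent of C10.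

9 ⇒ 8 ⇒ 7 ⇒ 6 ⇒ 5 ⇒ 4 ⇒ 2 ⇒ 1 (via 3). The alkyne carbon C2 is added by one-carbon homologation of the C1 aldehyde level; the two carboxyls of 1 are told apart by a cyclic acetal ester; C10 comes unchanged from the chiral pool and has no α-hydrogen to lose.

## Other disconnections considered

Alternative 1: The cut is C8–C9 of the carbocycle, a retro-[3,3] step that leads back to a six-membered ring carrying two alkenyl groups on adjacent carbons. Forward, the potassium alkoxide (KH, 18-crown-6) would rearrange by an anionic oxy-Cope shift to the ring-expanded dienone A1. In its favour: the ten-membered ring forms in a concerted, strain-releasing step without high dilution, both ring alkenes and both methyl groups come out of a chair-like transition state, the C8 oxygen is in place, and the starting terpene is cheap. Against it here: A1 has a C6 ketone and nothing at C1, C3 or C10, and it lacks C11–C13. The oxygen-bridged furanone would have to be built by several oxidations on a mobile cyclodecadiene that is prone to transannular cyclisation, with C10 set late by substrate control relative to remote C8; the three-carbon lactone unit would have to be attached at C7 next to the ketone, and C6 reduced, both diastereoselectively. Comparison: as a ring-forming event the pericyclic expansion is better than the late macrocyclisation of the chosen plan, and A1 is reached in fewer steps. The chosen plan is stronger on structure, because C10 comes from the chiral pool and C6, C7, C11 and C13 are assembled on a five-membered ring, and it should need fewer steps after the key step.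

Alternative 2: The cut is C5–C6, with CrCl2 and catalytic NiCl2 closing the ring from a Z-alkenyl iodide and a C6 aldehyde to give the carbinol A2, which lacks C13. In its favour: it is the same ring-closing bond that the chosen route uses in step 21, so on ring closure and on the origin of the C6 configuration the two plans are equal. The cyclisation substrate has no basic nitrogen, so unmasking and handling of the β-acyloxy aldehyde would be easier; on that point the alternative is better. Against it: C13 would have to be introduced after ring closure by enolising the lactone of a strained macrocycle that also holds the dienone and an oxygen at C6, which needs a strong base, protection of O6 and extra steps. Comparison: the chosen plan attaches C13 in the same flask as C6 and releases the alkene in one mild step; the alternative saves the amine handling but pays with a late, base-dependent methylenation. Step counts up to ring closure are about the same.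

Alternative 3: The cuts are O–C10 and C9–C10. Forward, Cu(hfacac)2 (copper bis(hexafluoroacetylacetonate)) would decompose an α-methyl diazo ketone, the pyran oxygen would capture the carbenoid at C10, and a [2,3] shift of the C7 vinyl group would give the bridged dienone A3. In its favour: one catalytic step would form the furanone ring, the carbocycle and the quaternary C10 centre, with the C4=C5 Z alkene already present and no high dilution; on construction of the two rings it is better than the chosen plan. Against it here: A3 has no lactone carbons and no C8 oxygen. The isolated C7=C8 alkene on a bridged medium ring would have to be turned regio- and stereoselectively into a trans C7–C and C8–O pair, C2–C3 would have to be dehydrogenated, and [1,2] shift or C–H insertion could compete in the key step. Comparison: the chosen plan builds the lactone triad first on a flat five-membered ring, where facial control is simple, and leaves ring strain to the end. The alternative gets the strained core early and cheaply but leaves the hardest functionalisation for the medium ring, so its total step count would probably be higher.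

Key step: step 12

Remarks on the chemistry:
- Butenolide 16 carries SiEt3 on both O10 and the alkyne terminus. A SiMe3 alkyne cap is judged less secure in the semi-hydrogenation of step 11 and toward the organolithium in HMPA; both SiEt3 groups fall in one fluoride step.
- The configurations of 16 (8S,10R) and 21 (7R,8S,10R,11S) match the target. The CIP label of C7 reads S whenever O6 is a free hydroxyl (34), with unchanged geometry.
- The sense of hydride delivery in step 10 is assumed by analogy with simple alkyl alkynyl ketones (alkynyl as the small group) and should be checked by Mosher ester analysis before going on.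

## Route

Step 1
Reactants: 1 (R)-citramalic acid
Product: 2 2-[(4R)-2,2,4-trimethyl-5-oxo-1,3-dioxolan-4-yl]acetic acid
Conditions: Me2C(OMe)2, TsOH·H2O (cat.), CH2Cl2, rt
Reagents that add atoms: 2,2-dimethoxypropane, COC(C)(C)OC
Why: Acetal-ester (dioxolanone) formation across the α-hydroxy acid; the five-membered ring forms in preference to any larger one, so the C1 carboxyl is masked and the C8 carboxyl stays free, and C10 comes unchanged from the chiral pool.

Step 2
Reactants: 2 2-[(4R)-2,2,4-trimethyl-5-oxo-1,3-dioxolan-4-yl]acetic acid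
Product: 4 (3R)-3-hydroxy-3-methyloxolan-2-one, via hydroxyethyl dioxolanone 3 (not isolated)
Conditions: BH3·SMe2, THF, 0 °C to rt; MeOH; then TsOH (cat.), CH2Cl2, rt
Reagents that add atoms: none
Why: Borane reduces the free carboxylic acid chemoselectively in the presence of the acetal ester; acid-catalysed transesterification (lactonisation) of the new primary alcohol onto the dioxolanone carbonyl then releases acetone and gives the five-membered lactone.

Step 3
Reactants: 4 (3R)-3-hydroxy-3-methyloxolan-2-one
Product: 5 (3R)-3-methyl-3-(triethylsilyloxy)oxolan-2-one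
Conditions: Et3SiOTf, 2,6-lutidine, CH2Cl2, −78 to 0 °C
Reagents that add atoms: triethylsilyl trifluoromethanesulfonate, CC[Si](CC)(CC)OS(=O)(=O)C(F)(F)F
Why: Silylation of a hindered tertiary alcohol with a silyl triflate and a non-nucleophilic base; the SiEt3 ether is stable to the coming hydride, base and organolithium steps and is removed by fluoride.

Step 4
Reactants: 5 (3R)-3-methyl-3-(triethylsilyloxy)oxolan-2-one
Product: 6 (3R)-3-methyl-3-(triethylsilyloxy)oxolan-2-ol (both anomers)
Conditions: i-Bu2AlH, CH2Cl2, −78 °C; aq. KNaC4H4O6 (Rochelle salt)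
Reagents that add atoms: none
Why: Partial reduction of a lactone to the lactol; the tetrahedral aluminate is stable at low temperature, and the quaternary C10 has no α-hydrogen to epimerise.

Step 5
Reactants: 6 (3R)-3-methyl-3-(triethylsilyloxy)oxolan-2-ol
Product: 7 (3R)-3-methyl-3-(triethylsilyloxy)pent-4-yn-1-ol
Conditions: dimethyl (1-diazo-2-oxopropyl)phosphonate, K2CO3, MeOH, 0 °C to rt
Reagents that add atoms: dimethyl (1-diazo-2-oxopropyl)phosphonate (Ohira–Bestmann reagent), COP(=O)(OC)C(=[N+]=[N-])C(C)=O
Why: Seyferth–Gilbert homologation in the Ohira–Bestmann variant acts on the open hydroxy aldehyde form of the lactol and adds alkyne carbon C2. A silyl shift between the two oxygens would be harmless, because step 6 silylates whichever hydroxyl is free.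

Step 6
Reactants: 7 (3R)-3-methyl-3-(triethylsilyloxy)pent-4-yn-1-ol
Product: 8 (3R)-3-methyl-3,5-bis(triethylsilyloxy)-1-(triethylsilyl)pent-1-yne
Conditions: n-BuLi (2.2 equiv), THF, −78 °C; Et3SiCl, −78 °C to rt
Reagents that add atoms: chlorotriethylsilane, CC[Si](Cl)(CC)CC
Why: Double deprotonation (alkoxide and acetylide) followed by O- and C-silylation; the alkyne C–H must be capped before the hydrogenation of step 11 and the organolithium of step 12.

Step 7
Reactants: 8 (3R)-3-methyl-3,5-bis(triethylsilyloxy)-1-(triethylsilyl)pent-1-yne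
Product: 9 (3R)-3-methyl-3-(triethylsilyloxy)-5-(triethylsilyl)pent-4-ynal
Conditions: (COCl)2, DMSO, CH2Cl2, −78 to −40 °C; Et3N, −78 °C to rt
Reagents that add atoms: none
Why: Swern oxidation applied directly to a primary triethylsilyl ether, which is cleaved and oxidised in one operation, while the tertiary silyl ether and the alkynylsilane are inert; the β-silyloxy aldehyde is used at once.

Step 8
Reactants: 9 (3R)-3-methyl-3-(triethylsilyloxy)-5-(triethylsilyl)pent-4-ynal; 10 methyl propiolate
Product: 12 methyl (6R)-4-hydroxy-6-methyl-6-(triethylsilyloxy)-8-(triethylsilyl)octa-2,7-diynoate (both C4 epimers), via methyl 3-lithiopropiolate 11 (not isolated)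
Conditions: LiN(SiMe3)2, THF, −78 °C; then 9, −78 °C; aq. NH4Cl
Reagents that add atoms: none
Why: 1,2-Addition of a lithium acetylide to an aldehyde forms C7–C8; no selectivity is needed because C8 is re-set in step 10.

Step 9
Reactants: 12 methyl (6R)-4-hydroxy-6-methyl-6-(triethylsilyloxy)-8-(triethylsilyl)octa-2,7-diynoate
Product: 13 methyl (6R)-6-methyl-4-oxo-6-(triethylsilyloxy)-8-(triethylsilyl)octa-2,7-diynoate
Conditions: Dess–Martin periodinane, NaHCO3, CH2Cl2, 0 °C to rt
Reagents that add atoms: none
Why: Dess–Martin oxidation of a propargylic alcohol to the ynone under buffered, non-basic conditions, which avoids β-elimination of the C10 silyloxy group.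

Step 10
Reactants: 13 methyl (6R)-6-methyl-4-oxo-6-(triethylsilyloxy)-8-(triethylsilyl)octa-2,7-diynoate
Product: 14 methyl (4S,6R)-4-hydroxy-6-methyl-6-(triethylsilyloxy)-8-(triethylsilyl)octa-2,7-diynoate
Conditions: (S)-Alpine-Borane (B-isopinocampheyl-9-borabicyclo[3.3.1]nonane from (−)-α-pinene), THF, rt; CH3CHO; then HOCH2CH2NH2, Et2O
Reagents that add atoms: none
Why: Alpine-Borane (Midland) reduction of an activated ynone; in the boat-like transition state the linear alkynoate takes the small-group position, so the reagent from (−)-α-pinene should give the 4S carbinol (C8 S) under reagent control, largely independent of the remote C10 centre.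

Step 11
Reactants: 14 methyl (4S,6R)-4-hydroxy-6-methyl-6-(triethylsilyloxy)-8-(triethylsilyl)octa-2,7-diynoate
Product: 16 (5S)-5-[(2R)-2-methyl-2-(triethylsilyloxy)-4-(triethylsilyl)but-3-yn-1-yl]furan-2(5H)-one, via Z-hydroxy enoate 15 (not isolated)
Conditions: H2 (1 atm), Pd/CaCO3 poisoned with Pb(OAc)2 (Lindlar catalyst), quinoline, EtOAc, rt; then PPTS (cat.), CH2Cl2, rt
Reagents that add atoms: none
Why: Lindlar cis-semihydrogenation takes the electron-poor, unhindered ynoate, while the SiEt3-capped alkyne next to quaternary C10 is shielded; the Z γ-hydroxy enoate then lactonises to the butenolide with loss of methanol, and C8 is untouched.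

Step 12
Reactants: 16 (5S)-5-[(2R)-2-methyl-2-(triethylsilyloxy)-4-(triethylsilyl)but-3-yn-1-yl]furan-2(5H)-one; 17 1,3-dithiane; 18 N,N-dimethylmethyleneiminium iodide
Product: 21 (3S,4R,5S)-3-[(dimethylamino)methyl]-4-(1,3-dithian-2-yl)-5-[(2R)-2-methyl-2-(triethylsilyloxy)-4-(triethylsilyl)but-3-yn-1-yl]oxolan-2-one, via 2-lithio-1,3-dithiane 19 (not isolated), via lithium lactone enolate 20 (not isolated)
Conditions: 17, n-BuLi, THF, −30 °C; HMPA, −78 °C; 16, −78 °C; then 18, −78 to −20 °C; aq. NaHCO3
Reagents that add atoms: none
Why: The sulfur-stabilised carbanion 19, present as a solvent-separated ion pair in THF–HMPA, attacks the β-carbon C7 of 16 (conjugate addition) to give the lithium enolate 20, which is C-alkylated at C11 by the iminium ion of 18 (Mannich reaction), forming C6–C7 and C11–C13 in one flask. The closest known reaction type is the tandem conjugate addition of lithiated thioacetals to γ-substituted butenolides with trapping of the enolate by an electrophile, joined to the standard aminomethylation of lactone enolates. No ring is closed or opened; the existing five-membered lactone only changes from sp2 to sp3 at C7 and C11. C7 is controlled by the C8 centre: the nucleophile enters the flat butenolide on the face opposite the C9 side chain, so C6 and C9 end up trans (7R). C11 is controlled by C7: the iminium ion approaches the enolate anti to the bulky dithianyl group, which should give the 7,11-trans product (11S), and this centre is removed later so its selectivity is not critical. The step needs 1,4- over 1,2-addition and addition over removal of the C8 proton; the first is secured by HMPA and the low carbonyl reactivity of a lactone, the second by working at −78 °C, where attack at the unhindered β-carbon should be faster than deprotonation. The SiEt3 caps leave no acidic alkyne C–H for the organolithium and no acetylide that could intercept 18. The dithiane C6–H of the adduct is much less acidic than the lactone α-position, so the enolate should persist until 18 is added.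

Step 13
Reactants: 21 (3S,4R,5S)-3-[(dimethylamino)methyl]-4-(1,3-dithian-2-yl)-5-[(2R)-2-methyl-2-(triethylsilyloxy)-4-(triethylsilyl)but-3-yn-1-yl]oxolan-2-one
Product: 22 (3S,4R,5S)-3-[(dimethylamino)methyl]-4-(1,3-dithian-2-yl)-5-[(2R)-2-hydroxy-2-methylbut-3-yn-1-yl]oxolan-2-one
Conditions: Bu4NF, AcOH, THF, 0 °C to rt
Reagents that add atoms: none
Why: Fluoride-mediated desilylation removes the alkynyl and the tertiary O-silyl group in one operation; buffering with acetic acid limits base-induced loss of dimethylamine from the β-amino lactone, and any epimerisation at C11 is without consequence.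

Step 14
Reactants: 23 prop-2-yn-1-ol
Product: 25 (2Z)-3-iodo-2-methylprop-2-en-1-ol, via alkenylmagnesium alkoxide 24 (not isolated)
Conditions: MeMgBr (3 equiv), CuI (10 mol %), THF, −10 °C to rt; I2, −78 to 0 °C
Reagents that add atoms: methylmagnesium bromide, C[Mg]Br; iodine, II
Why: Copper-catalysed anti carbomagnesiation of the propargylic alkoxide puts the methyl group (C15) on C4 and magnesium on C5 cis to the CH2O group through a five-membered chelate; iodinolysis with retention gives the Z iodide.

Step 15
Reactants: 25 (2Z)-3-iodo-2-methylprop-2-en-1-ol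
Product: 26 (2Z)-3-iodo-2-methylprop-2-enal
Conditions: MnO2, CH2Cl2, rt, dark
Reagents that add atoms: none
Why: Allylic oxidation with MnO2 under neutral conditions; light and acid are excluded to keep the Z geometry of the β-iodo enal.

Step 16
Reactants: 26 (2Z)-3-iodo-2-methylprop-2-enal
Product: 27 (2Z)-3-iodo-2-methylprop-2-enoic acid
Conditions: NaClO2, NaH2PO4, 2-methylbut-2-ene, t-BuOH/H2O, 0 °C to rt
Reagents that add atoms: sodium chlorite, [Na+].[O-]Cl=O
Why: Pinnick oxidation converts the enal to the acid without touching the alkene or the C–I bond; the alkene scavenger removes hypochlorous acid.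

Step 17
Reactants: 27 (2Z)-3-iodo-2-methylprop-2-enoic acid
Product: 28 (2Z)-3-iodo-2-methylprop-2-enoyl chloride
Conditions: 1-chloro-N,N,2-trimethylprop-1-en-1-amine, CH2Cl2, 0 °C to rt; solution used directly
Reagents that add atoms: 1-chloro-N,N,2-trimethylprop-1-en-1-amine (Ghosez's reagent), CC(C)=C(Cl)N(C)C
Why: Acid chloride formation with a chloroenamine under neutral conditions, so no HCl is present to isomerise the Z-iodoalkene or exchange iodide for chloride.

Step 18
Reactants: 22 (3S,4R,5S)-3-[(dimethylamino)methyl]-4-(1,3-dithian-2-yl)-5-[(2R)-2-hydroxy-2-methylbut-3-yn-1-yl]oxolan-2-one; 28 (2Z)-3-iodo-2-methylprop-2-enoyl chloride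
Product: 29 (3S,4R,5S)-3-[(dimethylamino)methyl]-4-(1,3-dithian-2-yl)-5-[(2R,6Z)-2-hydroxy-7-iodo-2,6-dimethyl-5-oxohept-6-en-3-yn-1-yl]oxolan-2-one
Conditions: CuI (10 mol %), i-Pr2NEt, THF, 0 °C to rt
Reagents that add atoms: none
Why: Copper-catalysed acylation of a terminal alkyne with an acid chloride forms C2–C3 through a copper acetylide made with an amine base, so no strong base meets the acidic C11–H of the lactone. Palladium is left out so that the alkenyl iodide is not activated, and the hindered tertiary alcohol should not be acylated without an acyl-transfer catalyst.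

Step 19
Reactants: 29 (3S,4R,5S)-3-[(dimethylamino)methyl]-4-(1,3-dithian-2-yl)-5-[(2R,6Z)-2-hydroxy-7-iodo-2,6-dimethyl-5-oxohept-6-en-3-yn-1-yl]oxolan-2-one
Product: 31 (3S,4R,5S)-3-[(dimethylamino)methyl]-4-(1,3-dithian-2-yl)-5-({(2R)-5-[(1Z)-1-iodoprop-1-en-2-yl]-2-methyl-3-oxo-2,3-dihydrofuran-2-yl}methyl)oxolan-2-one, via diethylamino enone 30 (not isolated)
Conditions: Et2NH (1.1 equiv), EtOH/THF, 0 °C; then AcOH, H2O, rt
Reagents that add atoms: none
Why: Amine-mediated isomerisation of a γ-hydroxy ynone to a 3(2H)-furanone: conjugate addition of the amine at C1 gives enaminone 30, the C10 hydroxyl adds to the C3 carbonyl (5-exo-trig), water is lost and the iminium is hydrolysed to the C1 ketone. The ynone should react much faster than the α-methyl β-iodo enone, and after the first addition the carbonyl is a deactivated vinylogous amide, so one equivalent of amine at 0 °C should leave C5–I alone.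

Step 20
Reactants: 31 (3S,4R,5S)-3-[(dimethylamino)methyl]-4-(1,3-dithian-2-yl)-5-({(2R)-5-[(1Z)-1-iodoprop-1-en-2-yl]-2-methyl-3-oxo-2,3-dihydrofuran-2-yl}methyl)oxolan-2-one
Product: 32 (2S,3R,4S)-4-[(dimethylamino)methyl]-2-({(2R)-5-[(1Z)-1-iodoprop-1-en-2-yl]-2-methyl-3-oxo-2,3-dihydrofuran-2-yl}methyl)-5-oxooxolane-3-carbaldehyde
Conditions: Hg(ClO4)2·3H2O, CaCO3, THF/H2O, 0 °C, short contact; used at once
Reagents that add atoms: water, O
Why: Thiophilic metal-assisted hydrolysis of the dithiane under carbonate buffering is fast at 0 °C and leaves the alkenyl iodide, the furanone and the tertiary amine intact; the β-acyloxy aldehyde is not stored.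

Step 21
Reactants: 32 (2S,3R,4S)-4-[(dimethylamino)methyl]-2-({(2R)-5-[(1Z)-1-iodoprop-1-en-2-yl]-2-methyl-3-oxo-2,3-dihydrofuran-2-yl}methyl)-5-oxooxolane-3-carbaldehyde
Product: 34 (4Z,6R,7S,8S,10R,11S)-13-(dimethylamino)-6-hydroxy-1-oxo-3,10-epoxygermacra-2,4-dien-12,8-olide, via alkenylchromium dichloride 33 (not isolated)
Conditions: CrCl2 (excess), NiCl2 (cat.), degassed DMSO, high dilution (slow addition), rt
Reagents that add atoms: none
Why: Nozaki–Hiyama–Kishi reaction: nickel-catalysed insertion into C5–I and transmetalation give alkenylchromium 33 with retention of the Z geometry, which adds only to the aldehyde and closes the ten-membered ring at C5–C6. The trans lactone and the rigid furanone restrict the ring-closing conformers, and addition to the aldehyde face that keeps the C6 oxygen on the outside of the forming ring should give the 6R carbinol.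

Step 22
Reactants: 35 tiglic acid
Product: 36 (2E)-2-methylbut-2-en-1-ol
Conditions: LiAlH4, Et2O, 0 °C
Reagents that add atoms: none
Why: Hydride reduction of the carboxylic acid to the allylic alcohol; the E geometry, which places the two methyl groups cis, is retained.

Step 23
Reactants: 36 (2E)-2-methylbut-2-en-1-ol
Product: 37 [(2R,3R)-2,3-dimethyloxiran-2-yl]methanol
Conditions: Ti(OiPr)4 (cat.), D-(−)-diethyl tartrate (cat.), t-BuOOH, 4 Å molecular sieves, CH2Cl2, −20 °C
Reagents that add atoms: tert-butyl hydroperoxide, CC(C)(C)OO
Why: Sharpless asymmetric epoxidation of a trisubstituted E allylic alcohol; D-(−)-tartrate gives the 2R,3R epoxy alcohol (L-(+)-tartrate gives 2S,3S with E-2-alken-1-ols), and syn delivery of oxygen keeps the two methyl groups cis.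

Step 24
Reactants: 37 [(2R,3R)-2,3-dimethyloxiran-2-yl]methanol
Product: 38 (2S,3R)-2,3-dimethyloxirane-2-carboxylic acid
Conditions: TEMPO (cat.), PhI(OAc)2, MeCN/H2O, rt
Reagents that add atoms: water, O
Why: Nitroxyl-catalysed oxidation of the primary alcohol through the aldehyde hydrate to the acid under near-neutral conditions that do not open the epoxide; the label at C2 changes from R to S only because the carboxyl outranks C3.

Step 25
Reactants: 34 (4Z,6R,7S,8S,10R,11S)-13-(dimethylamino)-6-hydroxy-1-oxo-3,10-epoxygermacra-2,4-dien-12,8-olide; 38 (2S,3R)-2,3-dimethyloxirane-2-carboxylic acid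
Product: 40 (4Z,6R,7R,8S,10R,11S)-13-(dimethylamino)-6-{[(2S,3R)-2,3-dimethyloxirane-2-carbonyl]oxy}-1-oxo-3,10-epoxygermacra-2,4-dien-12,8-olide, via mixed trichlorobenzoic anhydride 39 (not isolated)
Conditions: 38, 2,4,6-Cl3C6H2COCl, Et3N, toluene, rt; then 34, DMAP, toluene, rt
Reagents that add atoms: none
Why: Yamaguchi esterification couples a hindered α,α-disubstituted acid with a hindered allylic carbinol through a mixed anhydride with retention at C6; doing it while C13 is still an amine keeps the free O6 away from the later basic step and from any lactone migration.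

Step 26
Reactants: 40 (4Z,6R,7R,8S,10R,11S)-13-(dimethylamino)-6-{[(2S,3R)-2,3-dimethyloxirane-2-carbonyl]oxy}-1-oxo-3,10-epoxygermacra-2,4-dien-12,8-olide
Product: 42 (4Z,6R,7R,8S,10R)-6-{[(2S,3R)-2,3-dimethyloxirane-2-carbonyl]oxy}-1-oxo-3,10-epoxygermacra-2,4,11(13)-trien-12,8-olide, via trimethylammonium iodide 41 (not isolated)
Conditions: MeI, THF, rt; concentrate; aq. NaHCO3, EtOAc, rt
Reagents that add atoms: none
Why: N-methylation gives a quaternary ammonium salt β to the lactone carbonyl, which undergoes E1cB (Hofmann-type) elimination with mild base to the exocyclic methylene and removes the C11 centre; epoxide, ester and furanone should tolerate neutral methyl iodide and hydrogencarbonate.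

## Compound list

1 | (R)-citramalic acid, (2R)-2-hydroxy-2-methylbutanedioic acid | OC(=O)C[C@@](C)(O)C(=O)O | starting material
2 | 2-[(4R)-2,2,4-trimethyl-5-oxo-1,3-dioxolan-4-yl]acetic acid | OC(=O)C[C@@]1(C)OC(C)(C)OC1=O | intermediate
3 | (5R)-5-(2-hydroxyethyl)-2,2,5-trimethyl-1,3-dioxolan-4-one | OCC[C@@]1(C)OC(C)(C)OC1=O | intermediate
4 | (3R)-3-hydroxy-3-methyloxolan-2-one | O=C1OCC[C@@]1(C)O | intermediate
5 | (3R)-3-methyl-3-(triethylsilyloxy)oxolan-2-one | O=C1OCC[C@@]1(C)O[Si](CC)(CC)CC | intermediate
6 | (3R)-3-methyl-3-(triethylsilyloxy)oxolan-2-ol, both anomers | OC1OCC[C@@]1(C)O[Si](CC)(CC)CC | intermediate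
7 | (3R)-3-methyl-3-(triethylsilyloxy)pent-4-yn-1-ol | OCC[C@@](C)(O[Si](CC)(CC)CC)C#C | intermediate
8 | (3R)-3-methyl-3,5-bis(triethylsilyloxy)-1-(triethylsilyl)pent-1-yne | CC[Si](CC)(CC)OCC[C@@](C)(O[Si](CC)(CC)CC)C#C[Si](CC)(CC)CC | intermediate
9 | (3R)-3-methyl-3-(triethylsilyloxy)-5-(triethylsilyl)pent-4-ynal | O=CC[C@@](C)(O[Si](CC)(CC)CC)C#C[Si](CC)(CC)CC | intermediate
10 | methyl propiolate | C#CC(=O)OC | starting material
11 | methyl 3-lithiopropiolate | [Li]C#CC(=O)OC | intermediate
12 | methyl (6R)-4-hydroxy-6-methyl-6-(triethylsilyloxy)-8-(triethylsilyl)octa-2,7-diynoate, both C4 epimers | COC(=O)C#CC(O)C[C@@](C)(O[Si](CC)(CC)CC)C#C[Si](CC)(CC)CC | intermediate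
13 | methyl (6R)-6-methyl-4-oxo-6-(triethylsilyloxy)-8-(triethylsilyl)octa-2,7-diynoate | COC(=O)C#CC(=O)C[C@@](C)(O[Si](CC)(CC)CC)C#C[Si](CC)(CC)CC | intermediate
14 | methyl (4S,6R)-4-hydroxy-6-methyl-6-(triethylsilyloxy)-8-(triethylsilyl)octa-2,7-diynoate | COC(=O)C#C[C@@H](O)C[C@@](C)(O[Si](CC)(CC)CC)C#C[Si](CC)(CC)CC | intermediate
15 | methyl (2Z,4S,6R)-4-hydroxy-6-methyl-6-(triethylsilyloxy)-8-(triethylsilyl)oct-2-en-7-ynoate | COC(=O)/C=C\[C@@H](O)C[C@@](C)(O[Si](CC)(CC)CC)C#C[Si](CC)(CC)CC | intermediate
16 | (5S)-5-[(2R)-2-methyl-2-(triethylsilyloxy)-4-(triethylsilyl)but-3-yn-1-yl]furan-2(5H)-one | O=C1C=C[C@H](C[C@@](C)(O[Si](CC)(CC)CC)C#C[Si](CC)(CC)CC)O1 | intermediate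
17 | 1,3-dithiane | C1CSCSC1 | starting material
18 | N,N-dimethylmethyleneiminium iodide | C=[N+](C)C.[I-] | starting material
19 | 2-lithio-1,3-dithiane | [Li]C1SCCCS1 | intermediate
20 | lithium (4R,5S)-4-(1,3-dithian-2-yl)-5-[(2R)-2-methyl-2-(triethylsilyloxy)-4-(triethylsilyl)but-3-yn-1-yl]-4,5-dihydrofuran-2-olate | [Li]OC1=C[C@@H](C2SCCCS2)[C@H](C[C@@](C)(O[Si](CC)(CC)CC)C#C[Si](CC)(CC)CC)O1 | intermediate
21 | (3S,4R,5S)-3-[(dimethylamino)methyl]-4-(1,3-dithian-2-yl)-5-[(2R)-2-methyl-2-(triethylsilyloxy)-4-(triethylsilyl)but-3-yn-1-yl]oxolan-2-one | CN(C)C[C@H]1C(=O)O[C@@H](C[C@@](C)(O[Si](CC)(CC)CC)C#C[Si](CC)(CC)CC)[C@@H]1C1SCCCS1 | intermediate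
22 | (3S,4R,5S)-3-[(dimethylamino)methyl]-4-(1,3-dithian-2-yl)-5-[(2R)-2-hydroxy-2-methylbut-3-yn-1-yl]oxolan-2-one | CN(C)C[C@H]1C(=O)O[C@@H](C[C@@](C)(O)C#C)[C@@H]1C1SCCCS1 | intermediate
23 | prop-2-yn-1-ol | C#CCO | starting material
24 | bromomagnesium (2Z)-3-(bromomagnesio)-2-methylprop-2-en-1-olate | C/C(=C/[Mg]Br)CO[Mg]Br | intermediate
25 | (2Z)-3-iodo-2-methylprop-2-en-1-ol | C/C(=C/I)CO | intermediate
26 | (2Z)-3-iodo-2-methylprop-2-enal | C/C(=C/I)C=O | intermediate
27 | (2Z)-3-iodo-2-methylprop-2-enoic acid | C/C(=C/I)C(=O)O | intermediate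
28 | (2Z)-3-iodo-2-methylprop-2-enoyl chloride | C/C(=C/I)C(=O)Cl | intermediate
29 | (3S,4R,5S)-3-[(dimethylamino)methyl]-4-(1,3-dithian-2-yl)-5-[(2R,6Z)-2-hydroxy-7-iodo-2,6-dimethyl-5-oxohept-6-en-3-yn-1-yl]oxolan-2-one | CN(C)C[C@H]1C(=O)O[C@@H](C[C@@](C)(O)C#CC(=O)/C(C)=C\I)[C@@H]1C1SCCCS1 | intermediate
30 | (3S,4R,5S)-5-[(2R,3E,6Z)-3-(diethylamino)-2-hydroxy-7-iodo-2,6-dimethyl-5-oxohepta-3,6-dien-1-yl]-3-[(dimethylamino)methyl]-4-(1,3-dithian-2-yl)oxolan-2-one | CN(C)C[C@H]1C(=O)O[C@@H](C[C@@](C)(O)/C(N(CC)CC)=C\C(=O)/C(C)=C\I)[C@@H]1C1SCCCS1 | intermediate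
31 | (3S,4R,5S)-3-[(dimethylamino)methyl]-4-(1,3-dithian-2-yl)-5-({(2R)-5-[(1Z)-1-iodoprop-1-en-2-yl]-2-methyl-3-oxo-2,3-dihydrofuran-2-yl}methyl)oxolan-2-one | CN(C)C[C@H]1C(=O)O[C@@H](C[C@@]2(C)OC(=CC2=O)/C(C)=C\I)[C@@H]1C1SCCCS1 | intermediate
32 | (2S,3R,4S)-4-[(dimethylamino)methyl]-2-({(2R)-5-[(1Z)-1-iodoprop-1-en-2-yl]-2-methyl-3-oxo-2,3-dihydrofuran-2-yl}methyl)-5-oxooxolane-3-carbaldehyde | CN(C)C[C@H]1C(=O)O[C@@H](C[C@@]2(C)OC(=CC2=O)/C(C)=C\I)[C@@H]1C=O | intermediate
33 | alkenylchromium dichloride of 32 (CrCl2 on C5 in place of iodine, Z geometry kept) | CN(C)C[C@H]1C(=O)O[C@@H](C[C@@]2(C)OC(=CC2=O)/C(C)=C\[Cr](Cl)Cl)[C@@H]1C=O | intermediate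
34 | (4Z,6R,7S,8S,10R,11S)-13-(dimethylamino)-6-hydroxy-1-oxo-3,10-epoxygermacra-2,4-dien-12,8-olide | CN(C)C[C@H]1C(=O)O[C@H]2C[C@@]3(C)OC(=CC3=O)/C(C)=C\[C@@H](O)[C@H]12 | intermediate
35 | tiglic acid, (2E)-2-methylbut-2-enoic acid | C/C=C(\C)C(=O)O | starting material
36 | (2E)-2-methylbut-2-en-1-ol | C/C=C(\C)CO | intermediate
37 | [(2R,3R)-2,3-dimethyloxiran-2-yl]methanol | OC[C@@]1(C)O[C@@H]1C | intermediate
38 | (2S,3R)-2,3-dimethyloxirane-2-carboxylic acid | OC(=O)[C@@]1(C)O[C@@H]1C | intermediate
39 | (2S,3R)-2,3-dimethyloxirane-2-carboxylic 2,4,6-trichlorobenzoic anhydride | O=C(OC(=O)[C@@]1(C)O[C@@H]1C)c1c(Cl)cc(Cl)cc1Cl | intermediate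
40 | (4Z,6R,7R,8S,10R,11S)-13-(dimethylamino)-6-{[(2S,3R)-2,3-dimethyloxirane-2-carbonyl]oxy}-1-oxo-3,10-epoxygermacra-2,4-dien-12,8-olide | CN(C)C[C@H]1C(=O)O[C@H]2C[C@@]3(C)OC(=CC3=O)/C(C)=C\[C@@H](OC(=O)[C@@]3(C)O[C@@H]3C)[C@H]12 | intermediate
41 | N,N,N-trimethylammonium iodide of 40 (NMe3+ on C13) | C[N+](C)(C)C[C@H]1C(=O)O[C@H]2C[C@@]3(C)OC(=CC3=O)/C(C)=C\[C@@H](OC(=O)[C@@]3(C)O[C@@H]3C)[C@H]12.[I-] | intermediate
42 | (4Z,6R,7R,8S,10R)-6-{[(2S,3R)-2,3-dimethyloxirane-2-carbonyl]oxy}-1-oxo-3,10-epoxygermacra-2,4,11(13)-trien-12,8-olide (CNP0258430.2) | C=C1C(=O)O[C@H]2C[C@@]3(C)OC(=CC3=O)/C(C)=C\[C@@H](OC(=O)[C@@]3(C)O[C@@H]3C)[C@H]12 | target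

## Step count and least certain steps

Total step count: 26. Longest linear sequence: 19 steps (steps 1–13, 18–21, 25 and 26). The iodoacryloyl branch (steps 14–17) and the epoxy acid branch (steps 22–24) are convergent.

Step 12 (key step). The unsubstituted lithiodithiane is hard and basic, so 1,2-addition to the lactone carbonyl or removal of the C8 proton may compete with conjugate addition; the latter would erode the C8 configuration through the 2-oxidofuran. Incomplete trapping of the enolate is a second risk. Fallback: starting from 16, the softer, bulkier and less basic 2-lithio-2-(trimethylsilyl)-1,3-dithiane would be used as the 1,4-donor with the same trapping by 18. This should give (3S,4R,5S)-3-[(dimethylamino)methyl]-5-[(2R)-2-methyl-2-(triethylsilyloxy)-4-(triethylsilyl)but-3-yn-1-yl]-4-[2-(trimethylsilyl)-1,3-dithian-2-yl]oxolan-2-one F1. The fluoride treatment of step 13 would then also cleave the dithianyl C–Si bond, and the route is rejoined at 22.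

Step 18. The copper acetylide may form slowly in the presence of the chelating amine and dithiane, and the amine base or chloride may add to and eliminate from the β-iodo position, with loss of iodide or of the Z geometry. Fallback: starting from 22, the alkynylzinc made with Me2Zn in toluene/THF (which does not attack the lactone) would be added to aldehyde 26. This should give (3S,4R,5S)-3-[(dimethylamino)methyl]-4-(1,3-dithian-2-yl)-5-[(2R,6Z)-2,5-dihydroxy-7-iodo-2,6-dimethylhept-6-en-3-yn-1-yl]oxolan-2-one F2 as a mixture of carbinol epimers. Oxidation of the propargylic alcohol with MnO2 returns to the route at 29.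

Step 19. The secondary amine may also attack C5 of the β-iodo enone (vinylogous substitution of iodide), or scramble the alkene geometry by reversible addition. Fallback: starting from 29, an electrophilic instead of a nucleophilic activation would be used. A divalent mercury salt in dilute aqueous acid (HgO, H2SO4, aq. THF) should hydrate the ynone at C1, cyclodehydrate to the furanone and hydrolyse the dithiane in the same operation, with the substrate amine protonated. This comes back to the route at 32 and makes no new compound (F0).

Step 20. The liberated β-acyloxy aldehyde may epimerise at C7 or lose the C8 lactone oxygen by elimination, both helped by the internal amine; binding of mercury to the amine may also slow the hydrolysis. Fallback: starting from 31, alkylative hydrolysis with MeI and NaHCO3 in aqueous MeCN would cleave the dithiane and at the same time quaternise and eliminate the amine. This should give (2S,3R)-2-({(2R)-5-[(1Z)-1-iodoprop-1-en-2-yl]-2-methyl-3-oxo-2,3-dihydrofuran-2-yl}methyl)-4-methylidene-5-oxooxolane-3-carbaldehyde F3, which has no internal base. Ring closure with CrCl2 and catalytic NiCl2 would then give (4Z,6R,7S,8S,10R)-6-hydroxy-1-oxo-3,10-epoxygermacra-2,4,11(13)-trien-12,8-olide F4, and esterification with 38 through 39 returns to the route at 42.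

Step 21. Facial selectivity at C6 may be poor or of the wrong sense, and intermolecular coupling or reduction of the C5–I bond may compete with ring closure. Fallback: if the 6-epimer, (4Z,6S,7S,8S,10R,11S)-13-(dimethylamino)-6-hydroxy-1-oxo-3,10-epoxygermacra-2,4-dien-12,8-olide F5, is the main product, it would be esterified with 38 under Mitsunobu conditions (PPh3, diisopropyl azodicarboxylate). This inverts C6 and installs the ester in one step, and the route is rejoined at 40.

## Further compounds

F1 | step 12 | (3S,4R,5S)-3-[(dimethylamino)methyl]-5-[(2R)-2-methyl-2-(triethylsilyloxy)-4-(triethylsilyl)but-3-yn-1-yl]-4-[2-(trimethylsilyl)-1,3-dithian-2-yl]oxolan-2-one | CN(C)C[C@H]1C(=O)O[C@@H](C[C@@](C)(O[Si](CC)(CC)CC)C#C[Si](CC)(CC)CC)[C@@H]1C1([Si](C)(C)C)SCCCS1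
F2 | step 18 | (3S,4R,5S)-3-[(dimethylamino)methyl]-4-(1,3-dithian-2-yl)-5-[(2R,6Z)-2,5-dihydroxy-7-iodo-2,6-dimethylhept-6-en-3-yn-1-yl]oxolan-2-one, both C5 carbinol epimers | CN(C)C[C@H]1C(=O)O[C@@H](C[C@@](C)(O)C#CC(O)/C(C)=C\I)[C@@H]1C1SCCCS1
F0 | step 19 | none | none
F3 | step 20 | (2S,3R)-2-({(2R)-5-[(1Z)-1-iodoprop-1-en-2-yl]-2-methyl-3-oxo-2,3-dihydrofuran-2-yl}methyl)-4-methylidene-5-oxooxolane-3-carbaldehyde | C=C1C(=O)O[C@@H](C[C@@]2(C)OC(=CC2=O)/C(C)=C\I)[C@@H]1C=O
F4 | step 20 | (4Z,6R,7S,8S,10R)-6-hydroxy-1-oxo-3,10-epoxygermacra-2,4,11(13)-trien-12,8-olide | C=C1C(=O)O[C@H]2C[C@@]3(C)OC(=CC3=O)/C(C)=C\[C@@H](O)[C@H]12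
F5 | step 21 | (4Z,6S,7S,8S,10R,11S)-13-(dimethylamino)-6-hydroxy-1-oxo-3,10-epoxygermacra-2,4-dien-12,8-olide | CN(C)C[C@H]1C(=O)O[C@H]2C[C@@]3(C)OC(=CC3=O)/C(C)=C\[C@H](O)[C@H]12
A1 | alternative 1 | (2Z,6E,9S)-9-[(4-methoxybenzyl)oxy]-3,7-dimethylcyclodeca-2,6-dien-1-one | C1C(=O)/C=C(C)\CC/C=C(C)/C[C@@H]1OCc2ccc(OC)cc2
A2 | alternative 2 | (4Z,6R,7S,8S,10R)-6-hydroxy-1-oxo-3,10-epoxy-13-norgermacra-2,4-dien-12,8-olide | C1C(=O)O[C@H]2C[C@@]3(C)OC(=CC3=O)/C(C)=C\[C@@H](O)[C@H]12
A3 | alternative 3 | (3R,6S,10R)-6-(tert-butyldimethylsilyloxy)-3,10-epoxygermacra-4Z,7Z-dien-1-one skeleton without C11–C13, an 11-oxabicyclo[6.2.1]undecadienone | C[C@@]12C/C=C\[C@H](O[Si](C)(C)C(C)(C)C)/C=C(/C)[C@@H](CC1=O)O2
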